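The route rests on cutting the side chain between methylene C-4' and the tertiary carbinol C-3' (chain numbered C-1' to C-5' from the coumarin ether oxygen to the cyclohexanone ring CH). The key step, a lithiation–borylation, joins a ring-bearing primary boronic ester to the α-lithiated triisopropylbenzoate of an (S)-butan-2-ol unit: C-4' migrates from boron to C-3', the benzoate leaves, and oxidation turns C–B into the C-3' hydroxyl. It exploits the acyclic methyl carbinol C-3', whose C–C bond and configuration are created together, independent of the remote ring stereocentres. The boronate comes from (S)-linalool by an epoxide–allylsilane cyclisation; umbelliferone is attached last.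

Key step: step 9

Assumption: (S)-(+)-linalool of high enantiomeric purity is taken as commercially available; the ring ketone is carried as a silylated secondary alcohol (a temporary stereocentre) and restored in step 12.

Step 1
Reactants: 1 (S)-(+)-linalool
Product: 2 triethyl{[(3S)-3,7-dimethylocta-1,6-dien-3-yl]oxy}silane
Conditions: TESOTf, 2,6-lutidine, CH2Cl2, −78 → 0 °C
Reagents that add atoms: triethylsilyl trifluoromethanesulfonate, CC[Si](CC)(CC)OS(=O)(=O)C(F)(F)F
Why: Silylation of the tertiary alcohol with a silyl triflate and a hindered base should mask the hydroxyl for the later Lewis acid step without touching the stereocentre, which becomes the ring carbinol carbon of the target.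

Step 2
Reactants: 2 triethyl{[(3S)-3,7-dimethylocta-1,6-dien-3-yl]oxy}silane
Product: 3 triethyl{[(3S)-5-[(2R)-3,3-dimethyloxiran-2-yl]-3-methylpent-1-en-3-yl]oxy}silane
Conditions: D-fructose-derived Shi ketone (30 mol %), Oxone, K2CO3, Bu4NHSO4, MeCN/dimethoxymethane/aq. borate buffer (pH 10.5), 0 °C
Reagents that add atoms: Oxone (potassium peroxymonosulfate), [K+].[O-]S(=O)(=O)OO
Why: In this Shi asymmetric epoxidation the chiral dioxirane should attack only the electron-rich trisubstituted alkene (the vinyl group is too electron-poor), and the spiro transition state of the D-fructose-derived ketone should set the (R)-epoxide carbon under reagent control.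

Step 3
Reactants: 3 triethyl{[(3S)-5-[(2R)-3,3-dimethyloxiran-2-yl]-3-methylpent-1-en-3-yl]oxy}silane; 4 allyltrimethylsilane (5 equiv)
Product: 5 triethyl{[(2E,4S)-6-[(2R)-3,3-dimethyloxiran-2-yl]-4-methyl-1-(trimethylsilyl)hex-2-en-4-yl]oxy}silane
Conditions: Hoveyda–Grubbs II (10 mol %), CH2Cl2, 40 °C
Reagents that add atoms: none
Why: Olefin cross-metathesis of the hindered vinyl group, which cannot homodimerise next to its fully substituted carbon, with an excess of the unhindered allylsilane should give the E-allylsilane with loss of ethylene, the epoxide being inert to the ruthenium carbene.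

Step 4
Reactants: 5 triethyl{[(2E,4S)-6-[(2R)-3,3-dimethyloxiran-2-yl]-4-methyl-1-(trimethylsilyl)hex-2-en-4-yl]oxy}silane
Product: 6 (1R,3R,4S)-3-ethenyl-2,2,4-trimethyl-4-[(triethylsilyl)oxy]cyclohexan-1-ol
Conditions: BF3·OEt2, CH2Cl2, −78 °C; aq. NaHCO3
Reagents that add atoms: none
Why: In this Lewis acid-promoted epoxide–allylsilane cyclisation (intramolecular Hosomi–Sakurai type, SE2') the γ-carbon of the allylsilane should attack the tertiary epoxide carbon through a chair transition state with the epoxide oxygen and the allyl unit equatorial and the silyloxy group (not the methyl) axial, which sets the ring CH cis to both oxygens, and loss of silicon leaves the vinyl group.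

Step 5
Reactants: 6 (1R,3R,4S)-3-ethenyl-2,2,4-trimethyl-4-[(triethylsilyl)oxy]cyclohexan-1-ol
Product: 7 {[(1R,3R,4S)-3-ethenyl-2,2,4-trimethylcyclohexane-1,4-diyl]bis(oxy)}bis(triethylsilane)
Conditions: TESOTf, 2,6-lutidine, CH2Cl2, 0 °C
Reagents that add atoms: triethylsilyl trifluoromethanesulfonate, CC[Si](CC)(CC)OS(=O)(=O)C(F)(F)F
Why: Silyl triflate silylation of the hindered secondary alcohol should remove the last acidic proton of the ring fragment before the organolithium step.

Step 6
Reactants: 7 {[(1R,3R,4S)-3-ethenyl-2,2,4-trimethylcyclohexane-1,4-diyl]bis(oxy)}bis(triethylsilane)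
Product: 9 5,5-dimethyl-2-{2-[(1R,3R,6S)-2,2,6-trimethyl-3,6-bis(triethylsilyloxy)cyclohexyl]ethyl}-1,3,2-dioxaborinane, via catechol boronate 8 (not isolated)
Conditions: catecholborane, RhCl(PPh3)3 (2 mol %), THF, rt; then neopentyl glycol, rt
Reagents that add atoms: catecholborane, B1Oc2ccccc2O1; neopentyl glycol (2,2-dimethylpropane-1,3-diol), OCC(C)(C)CO
Why: Rhodium-catalysed anti-Markovnikov hydroboration of the terminal alkene should place boron on the terminal carbon (the future C-4'), and transesterification in the same flask should give the unhindered neopentyl glycol ester needed for step 9.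

Step 7
Reactants: 10 (R)-butane-1,3-diol
Product: 11 (2R)-4-[(tert-butyldimethylsilyl)oxy]butan-2-ol
Conditions: TBSCl, imidazole, CH2Cl2, 0 °C
Reagents that add atoms: tert-butyldimethylsilyl chloride, CC(C)(C)[Si](C)(C)Cl
Why: Silylation with the bulky chlorosilane should be selective for the primary over the secondary hydroxyl.

Step 8
Reactants: 11 (2R)-4-[(tert-butyldimethylsilyl)oxy]butan-2-ol
Product: 12 (2S)-4-[(tert-butyldimethylsilyl)oxy]butan-2-yl 2,4,6-triisopropylbenzoate
Conditions: 2,4,6-triisopropylbenzoic acid, PPh3, DIAD, THF, 0 °C → rt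
Reagents that add atoms: 2,4,6-triisopropylbenzoic acid, CC(C)c1cc(C(C)C)c(C(=O)O)c(C(C)C)c1
Why: Mitsunobu esterification should install the hindered benzoate with clean inversion, turning the (R)-alcohol into the (S)-ester whose carbinol carbon becomes C-3'.

Step 9
Reactants: 12 (2S)-4-[(tert-butyldimethylsilyl)oxy]butan-2-yl 2,4,6-triisopropylbenzoate (1.5 equiv); 9 5,5-dimethyl-2-{2-[(1R,3R,6S)-2,2,6-trimethyl-3,6-bis(triethylsilyloxy)cyclohexyl]ethyl}-1,3,2-dioxaborinane
Product: 16 (3R)-1-[(tert-butyldimethylsilyl)oxy]-3-methyl-5-[(1R,3R,6S)-2,2,6-trimethyl-3,6-bis(triethylsilyloxy)cyclohexyl]pentan-3-ol, via lithiated benzoate 13 (not isolated), via boronate complex 14 (not isolated), via tertiary boronic ester 15 (not isolated)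
Conditions: s-BuLi, TMEDA, CPME, −60 °C; then 9, −60 → 50 °C; then NaOH, H2O2, THF/H2O, 0 °C → rt
Reagents that add atoms: hydrogen peroxide, OO
Why: s-BuLi/TMEDA should remove the carbinol proton of 12 under direction of the benzoate carbonyl to give the configurationally stable α-oxy organolithium 13, which adds to boron of 9 with retention to form boronate complex 14; on warming the primary alkyl group (C-4') migrates from boron to C-3' antiperiplanar to the departing triisopropylbenzoate (inversion) to give tertiary boronic ester 15, and alkaline peroxide replaces boron by hydroxyl with retention. The closest known reaction type is the lithiation–borylation of secondary dialkyl 2,4,6-triisopropylbenzoates with neopentyl glycol boronic esters, a stereospecific 1,2-metallate rearrangement. No ring is closed. The new stereocentre C-3' is controlled by the configuration of 12 alone: the new C–C bond takes the place of the carbinol C–H with overall retention, so (S)-12 should give the (3R)-alcohol whatever the remote ring stereocentres are. The step needs selective α-deprotonation, complete capture of the hindered carbenoid and migration of carbon only; the carbonyl-directed lithiation, the unhindered primary neopentyl glycol boronate (whose oxygens cannot migrate) and a substrate free of acidic or electrophilic groups (all hydroxyls silylated, ketone carried as a silyl ether, coumarin not yet present) secure this.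

Step 10
Reactants: 16 (3R)-1-[(tert-butyldimethylsilyl)oxy]-3-methyl-5-[(1R,3R,6S)-2,2,6-trimethyl-3,6-bis(triethylsilyloxy)cyclohexyl]pentan-3-ol
Product: 17 (3R)-5-[(1R,3R,6S)-3,6-dihydroxy-2,2,6-trimethylcyclohexyl]-3-methylpentane-1,3-diol
Conditions: TBAF, THF, rt
Reagents that add atoms: none
Why: Fluoride-mediated desilylation should cleave the primary TBS ether and both TES ethers in one operation under non-acidic conditions that spare the two tertiary alcohols.

Step 11
Reactants: 17 (3R)-5-[(1R,3R,6S)-3,6-dihydroxy-2,2,6-trimethylcyclohexyl]-3-methylpentane-1,3-diol; 18 umbelliferone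
Product: 19 7-{[(3R)-5-[(1R,3R,6S)-3,6-dihydroxy-2,2,6-trimethylcyclohexyl]-3-hydroxy-3-methylpentyl]oxy}-2H-chromen-2-one
Conditions: PPh3, DIAD, THF, 0 °C → rt
Reagents that add atoms: none
Why: Mitsunobu etherification with the acidic phenol should occur only at the primary hydroxyl, because the neopentyl-type secondary and the two tertiary alcohols cannot undergo SN2 displacement.

Step 12
Reactants: 19 7-{[(3R)-5-[(1R,3R,6S)-3,6-dihydroxy-2,2,6-trimethylcyclohexyl]-3-hydroxy-3-methylpentyl]oxy}-2H-chromen-2-one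
Product: 20 7-{[(3R)-3-hydroxy-5-[(1R,6S)-6-hydroxy-2,2,6-trimethyl-3-oxocyclohexyl]-3-methylpentyl]oxy}-2H-chromen-2-one
Conditions: Dess–Martin periodinane, NaHCO3, CH2Cl2, rt
Reagents that add atoms: none
Why: Dess–Martin oxidation should convert the only secondary alcohol into the ring ketone, removing the temporary stereocentre, while the tertiary alcohols and the coumarin are inert.

Compound list
1 | (S)-(+)-linalool, (3S)-3,7-dimethylocta-1,6-dien-3-ol | CC(C)=CCC[C@](C)(O)C=C | starting material
2 | triethyl{[(3S)-3,7-dimethylocta-1,6-dien-3-yl]oxy}silane | CC(C)=CCC[C@](C)(O[Si](CC)(CC)CC)C=C | intermediate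
3 | triethyl{[(3S)-5-[(2R)-3,3-dimethyloxiran-2-yl]-3-methylpent-1-en-3-yl]oxy}silane | CC1(C)O[C@@H]1CC[C@](C)(O[Si](CC)(CC)CC)C=C | intermediate
4 | allyltrimethylsilane | C=CC[Si](C)(C)C | starting material
5 | triethyl{[(2E,4S)-6-[(2R)-3,3-dimethyloxiran-2-yl]-4-methyl-1-(trimethylsilyl)hex-2-en-4-yl]oxy}silane | CC1(C)O[C@@H]1CC[C@](C)(O[Si](CC)(CC)CC)/C=C/C[Si](C)(C)C | intermediate
6 | (1R,3R,4S)-3-ethenyl-2,2,4-trimethyl-4-[(triethylsilyl)oxy]cyclohexan-1-ol | CC1(C)[C@H](O)CC[C@](C)(O[Si](CC)(CC)CC)[C@@H]1C=C | intermediate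
7 | {[(1R,3R,4S)-3-ethenyl-2,2,4-trimethylcyclohexane-1,4-diyl]bis(oxy)}bis(triethylsilane) | CC1(C)[C@H](O[Si](CC)(CC)CC)CC[C@](C)(O[Si](CC)(CC)CC)[C@@H]1C=C | intermediate
8 | 2-{2-[(1R,3R,6S)-2,2,6-trimethyl-3,6-bis(triethylsilyloxy)cyclohexyl]ethyl}-1,3,2-benzodioxaborole (catechol boronate, not isolated) | CC1(C)[C@H](O[Si](CC)(CC)CC)CC[C@](C)(O[Si](CC)(CC)CC)[C@@H]1CCB2Oc3ccccc3O2 | intermediate
9 | 5,5-dimethyl-2-{2-[(1R,3R,6S)-2,2,6-trimethyl-3,6-bis(triethylsilyloxy)cyclohexyl]ethyl}-1,3,2-dioxaborinane | CC1(C)[C@H](O[Si](CC)(CC)CC)CC[C@](C)(O[Si](CC)(CC)CC)[C@@H]1CCB2OCC(C)(C)CO2 | intermediate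
10 | (R)-butane-1,3-diol | C[C@@H](O)CCO | starting material
11 | (2R)-4-[(tert-butyldimethylsilyl)oxy]butan-2-ol | C[C@@H](O)CCO[Si](C)(C)C(C)(C)C | intermediate
12 | (2S)-4-[(tert-butyldimethylsilyl)oxy]butan-2-yl 2,4,6-triisopropylbenzoate | C[C@H](OC(=O)c1c(C(C)C)cc(C(C)C)cc1C(C)C)CCO[Si](C)(C)C(C)(C)C | intermediate
13 | (2S)-4-[(tert-butyldimethylsilyl)oxy]-2-lithiobutan-2-yl 2,4,6-triisopropylbenzoate (lithiated benzoate, not isolated) | C[C@]([Li])(OC(=O)c1c(C(C)C)cc(C(C)C)cc1C(C)C)CCO[Si](C)(C)C(C)(C)C | intermediate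
14 | lithium boronate complex of 13 and 9: tetracoordinate boron bearing C-4', the (S)-configured C-3' (still carrying the benzoate) and the neopentyl glycolate (not isolated) | CC1(C)[C@H](O[Si](CC)(CC)CC)CC[C@](C)(O[Si](CC)(CC)CC)[C@@H]1CC[B-]2(OCC(C)(C)CO2)[C@@](C)(OC(=O)c3c(C(C)C)cc(C(C)C)cc3C(C)C)CCO[Si](C)(C)C(C)(C)C.[Li+] | intermediate
15 | 2-{(3S)-1-[(tert-butyldimethylsilyl)oxy]-3-methyl-5-[(1R,3R,6S)-2,2,6-trimethyl-3,6-bis(triethylsilyloxy)cyclohexyl]pentan-3-yl}-5,5-dimethyl-1,3,2-dioxaborinane (tertiary boronic ester, not isolated) | CC1(C)[C@H](O[Si](CC)(CC)CC)CC[C@](C)(O[Si](CC)(CC)CC)[C@@H]1CC[C@@](C)(B2OCC(C)(C)CO2)CCO[Si](C)(C)C(C)(C)C | intermediate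
16 | (3R)-1-[(tert-butyldimethylsilyl)oxy]-3-methyl-5-[(1R,3R,6S)-2,2,6-trimethyl-3,6-bis(triethylsilyloxy)cyclohexyl]pentan-3-ol | CC1(C)[C@H](O[Si](CC)(CC)CC)CC[C@](C)(O[Si](CC)(CC)CC)[C@@H]1CC[C@@](C)(O)CCO[Si](C)(C)C(C)(C)C | intermediate
17 | (3R)-5-[(1R,3R,6S)-3,6-dihydroxy-2,2,6-trimethylcyclohexyl]-3-methylpentane-1,3-diol | CC1(C)[C@H](O)CC[C@](C)(O)[C@@H]1CC[C@@](C)(O)CCO | intermediate
18 | umbelliferone (7-hydroxy-2H-chromen-2-one) | Oc1ccc2ccc(=O)oc2c1 | starting material
19 | 7-{[(3R)-5-[(1R,3R,6S)-3,6-dihydroxy-2,2,6-trimethylcyclohexyl]-3-hydroxy-3-methylpentyl]oxy}-2H-chromen-2-one | CC1(C)[C@H](O)CC[C@](C)(O)[C@@H]1CC[C@@](C)(O)CCOc1ccc2ccc(=O)oc2c1 | intermediate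
20 | 7-{[(3R)-3-hydroxy-5-[(1R,6S)-6-hydroxy-2,2,6-trimethyl-3-oxocyclohexyl]-3-methylpentyl]oxy}-2H-chromen-2-one (CNP0414652.1) | CC1(C)C(=O)CC[C@](C)(O)[C@@H]1CC[C@@](C)(O)CCOc1ccc2ccc(=O)oc2c1 | target

Total step count: 12. Longest linear sequence: 10 steps (steps 1–6 and 9–12); steps 7–8 make the second fragment.

Steps most likely to fail

Step 4 (ring closure). The silyl ether oxygen may open the activated epoxide itself, the tertiary allylic silyl ether may ionise and eliminate before the allylsilane attacks, or facial control in the chair transition state may be incomplete. The fallback closes the ring by a radical instead of a cation and uses no Lewis acid. It sets out from 3: cross-metathesis with methyl acrylate would give the enoate F1; titanocene(III) chloride (Cp2TiCl2, Mn, THF) would open the epoxide to the tertiary radical, which should close 6-exo onto the enoate through a chair-like transition state to give the hydroxy ester F2; silylation (TESOTf, 2,6-lutidine) would give the bis-silyl ester F3; LiAlH4 would give the primary alcohol F4; I2/PPh3/imidazole would give the iodide F5; and copper-catalysed borylation (CuI, PPh3, LiOMe, bis(neopentyl glycolato)diboron, DMF) would return to the route at 9.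

Step 9 (key coupling). Deprotonation of the unactivated secondary benzoate may stay incomplete, or the hindered boronate complex may revert to its components instead of rearranging. The fallback makes the same C-4'–C-3' bond by sp3–sp2 cross-coupling and sets the C-3' configuration afterwards. It sets out from 7: hydroboration with 9-BBN would give the B-alkyl borane F6, which is coupled in the same flask with (Z)-3-iodobut-2-en-1-ol (PdCl2(dppf), AsPh3, Cs2CO3, DMF/H2O; B-alkyl Suzuki–Miyaura coupling) to the (Z)-allylic alcohol F7; Sharpless asymmetric epoxidation (L-(+)-DET, Ti(OiPr)4, t-BuOOH, −20 °C) should give the (2S,3R)-epoxy alcohol F8; Red-Al should open it at C-2' to the 1,3-diol F9; and TBAF would return to the route at 17.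

Step 3 (cross-metathesis). The vinyl group next to the fully substituted silyloxy carbon may turn over slowly, so that self-metathesis of the allylsilane and catalyst decay take over. The fallback builds the allylsilane by carbonyl olefination instead of metathesis. It sets out from 3: ozonolysis (O3, CH2Cl2, −78 °C; PPh3) would give the aldehyde F10; Wittig reaction with Ph3P=CHCH2SiMe3 would give the (Z)-allylsilane F11; and cyclisation under the conditions of step 4 would return to the route at 6.

Further compounds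
F1 | step 4 | methyl (2E,4S)-6-[(2R)-3,3-dimethyloxiran-2-yl]-4-methyl-4-[(triethylsilyl)oxy]hex-2-enoate | CC1(C)O[C@@H]1CC[C@](C)(O[Si](CC)(CC)CC)/C=C/C(=O)OC
F2 | step 4 | methyl 2-[(1R,3R,6S)-3-hydroxy-2,2,6-trimethyl-6-[(triethylsilyl)oxy]cyclohexyl]acetate | CC1(C)[C@H](O)CC[C@](C)(O[Si](CC)(CC)CC)[C@@H]1CC(=O)OC
F3 | step 4 | methyl 2-[(1R,3R,6S)-2,2,6-trimethyl-3,6-bis(triethylsilyloxy)cyclohexyl]acetate | CC1(C)[C@H](O[Si](CC)(CC)CC)CC[C@](C)(O[Si](CC)(CC)CC)[C@@H]1CC(=O)OC
F4 | step 4 | 2-[(1R,3R,6S)-2,2,6-trimethyl-3,6-bis(triethylsilyloxy)cyclohexyl]ethan-1-ol | CC1(C)[C@H](O[Si](CC)(CC)CC)CC[C@](C)(O[Si](CC)(CC)CC)[C@@H]1CCO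
F5 | step 4 | {[(1R,3R,4S)-3-(2-iodoethyl)-2,2,4-trimethylcyclohexane-1,4-diyl]bis(oxy)}bis(triethylsilane) | CC1(C)[C@H](O[Si](CC)(CC)CC)CC[C@](C)(O[Si](CC)(CC)CC)[C@@H]1CCI
F6 | step 9 | 9-{2-[(1R,3R,6S)-2,2,6-trimethyl-3,6-bis(triethylsilyloxy)cyclohexyl]ethyl}-9-borabicyclo[3.3.1]nonane | CC1(C)[C@H](O[Si](CC)(CC)CC)CC[C@](C)(O[Si](CC)(CC)CC)[C@@H]1CCB2C3CCCC2CCC3
F7 | step 9 | (2Z)-3-methyl-5-[(1R,3R,6S)-2,2,6-trimethyl-3,6-bis(triethylsilyloxy)cyclohexyl]pent-2-en-1-ol | CC1(C)[C@H](O[Si](CC)(CC)CC)CC[C@](C)(O[Si](CC)(CC)CC)[C@@H]1CC/C(C)=C\CO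
F8 | step 9 | [(2S,3R)-3-methyl-3-{2-[(1R,3R,6S)-2,2,6-trimethyl-3,6-bis(triethylsilyloxy)cyclohexyl]ethyl}oxiran-2-yl]methanol | CC1(C)[C@H](O[Si](CC)(CC)CC)CC[C@](C)(O[Si](CC)(CC)CC)[C@@H]1CC[C@@]2(C)O[C@H]2CO
F9 | step 9 | (3R)-3-methyl-5-[(1R,3R,6S)-2,2,6-trimethyl-3,6-bis(triethylsilyloxy)cyclohexyl]pentane-1,3-diol | CC1(C)[C@H](O[Si](CC)(CC)CC)CC[C@](C)(O[Si](CC)(CC)CC)[C@@H]1CC[C@@](C)(O)CCO
F10 | step 3 | (2S)-4-[(2R)-3,3-dimethyloxiran-2-yl]-2-methyl-2-[(triethylsilyl)oxy]butanal | CC1(C)O[C@@H]1CC[C@](C)(O[Si](CC)(CC)CC)C=O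
F11 | step 3 | triethyl{[(2Z,4S)-6-[(2R)-3,3-dimethyloxiran-2-yl]-4-methyl-1-(trimethylsilyl)hex-2-en-4-yl]oxy}silane | CC1(C)O[C@@H]1CC[C@](C)(O[Si](CC)(CC)CC)/C=C\C[Si](C)(C)C
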